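Thursday's run falls in its tail from 45.2% at 5.00 d to 19.3% at 12.0 d, a reading of 0.122 d⁻¹.

| setting | Thursday's | Wednesday's | Tuesday's | flask |
|---|---|---|---|---|
| starting complex | 0.30 M | 0.30 M | 0.15 M | 0.30 M |
| incoming ligand | 1.3 M | 2 M | 0.90 M | 0.900 M |
| remark | run made earlier | run made earlier | run made earlier |  |
| time |  |  |  | 12 d |

| run | time / d | complex with one exchanged / % |
|---|---|---|
| Thursday's | 0.625 | 66.6 |
| Thursday's | 1.67 | 68.2 |
| Thursday's | 3.00 | 58.0 |
| Thursday's | 5.00 | 45.2 |
| Thursday's | 8.00 | 30.5 |
| Thursday's | 10.0 | 24.1 |
| Thursday's | 12.0 | 19.3 |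
| Wednesday's | 1.04 | 66.0 |
| Wednesday's | 1.67 | 58.3 |
| Wednesday's | 2.00 | 54.0 |
| Wednesday's | 3.00 | 42.5 |
| Wednesday's | 5.00 | 27.7 |
| Wednesday's | 8.00 | 14.8 |
| Wednesday's | 12.0 | 7.4 |
| Tuesday's | 1.04 | 75.2 |
| Tuesday's | 1.67 | 77.6 |
| Tuesday's | 3.00 | 69.1 |
| Tuesday's | 6.00 | 51.5 |
| Tuesday's | 12.0 | 29.4 |

(readings scatter by 0.5 percentage points)



* equivalents of incoming ligand to starting complex, everything else as given, that leave most complex with one exchanged at 12 d
* the amount of complex with one exchanged then, in percent of the starting complex charged
* the amount of complex with one exchanged with the amounts as given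

I read that tail as one molecule's second fork: the complex with one exchanged either waits or meets incoming ligand, a pseudo-first-order loss. So I divide by the ligand on hand, in equivalents of the charge. For Thursday's run I count 2.83 equivalents, after one for the first exchange and 0.5 more as my allowance for the second. That gives the exposure constant, the loss per day per equivalent on hand: 0.0429 d⁻¹.

But Thursday's tail, carried back to zero time, reaches 83.0%, not the whole charge, so I take that as the share passing the first fork. For the flask I count 1.50 equivalents on hand, so I give a molecule a survival chance of 46.2%, and I reckon 38.3%. In this reckoning fewer equivalents raise that chance, but the first exchange takes one equivalent of incoming ligand, so I look just above one.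

The forecast gives 37% as charged and 71% at 1.25 equiv, a yield it calls “uncertain if the loss grows at low ligand”; my figure stands above its 37%.

The flask gives 35.4%, and 1.16 equiv gives 72.0%, so the flask as charged keeps half of that best yield.

    starting complex + incoming ligand ⇌ leaving ligand + complex with one exchanged (K = 0.500, k = 0.192 M⁻¹ h⁻¹)
    complex with one exchanged + incoming ligand ⇌ leaving ligand + complex with two exchanged (K = 0.660, k = 0.00873 M⁻¹ h⁻¹)
    incoming ligand ⇌ dormant form (K = 0.567, k = 1.04 h⁻¹)
    leaving ligand + complex with one exchanged → side product (k = 0.179 M⁻¹ h⁻¹)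
    leaving ligand → by-product carried off (k = 0.196 h⁻¹)

For the neighbour with 1.5 M of incoming ligand I count 3.50 equivalents on hand, so my survival chance falls to 16.5% and I reckon 13.7%. That neighbour gives 14.2%, with 20.5% as side product and 65.3% as complex with two exchanged.

(All runs were generated by integration on assumed constants, noise included.)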